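**Retrosynthetic overview**
1. Target 20 ⇐ selective acetylation and 1,2-reduction of dienal 18 ⇐ amine-catalysed aldol condensation of bicyclic aldehyde 14 with hydroxy-enal 17 (side chain last).
2. 14 ⇐ conjugate addition of a formylmethyl equivalent to bridged enoate 9 from its open face (C3), then ester equilibration (C2).
3. 9 ⇐ selenolate-triggered Michael–aldol closure of the seven-membered ring (ring B, formed second; C1 fixed by the bridge) on cyclohexanone 6.
4. 6 ⇐ new silyl-transfer epoxide-opening cyclization of epoxy enol silane 5 (six-membered ring A, formed first; C6 quaternary centre by inversion).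
5. 5 ⇐ Shi epoxidation (sets C6 and C7) of achiral dienoate 3 ⇐ nerylacetone 1 + methyl acrylate 2 by cross-metathesis.

Assumption: nerylacetone is bought as the pure (5Z) isomer; the chiral ketone of step 2 is a catalyst, not a starting material.

Locants C1–C10 used below are those of the bicyclo[4.3.1]decane core of the target.

**Step 1**
Reactants: 1 nerylacetone [(5Z)-6,10-dimethylundeca-5,9-dien-2-one]; 2 methyl acrylate
Product: 3 methyl (2E,6Z)-6-methyl-10-oxoundeca-2,6-dienoate
Conditions: Hoveyda–Grubbs second-generation catalyst (3 mol %), 2 (5 equiv), CH2Cl2, 40 °C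
Reagents that add atoms: none
Why: Olefin cross-metathesis in which the prenyl terminus exchanges with the acrylate (isobutene lost, E-enoate formed), while the more hindered internal trisubstituted olefin, flanked by two methylene groups, should keep its Z geometry.

**Step 2**
Reactants: 3 methyl (2E,6Z)-6-methyl-10-oxoundeca-2,6-dienoate
Product: 4 methyl (2E)-5-[(2R,3S)-2-methyl-3-(3-oxobutyl)oxiran-2-yl]pent-2-enoate
Conditions: ent-Shi ketone (L-fructose-derived, 30 mol %), KHSO5 (as 2KHSO5·KHSO4·K2SO4), K2CO3, Bu4NHSO4, MeCN–CH2(OMe)2–aq. Na2B4O7 buffer (pH 10.5), 0 °C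
Reagents that add atoms: potassium peroxymonosulfate, [K+].[O-]S(=O)(=O)OO
Why: Shi asymmetric epoxidation (organocatalytic chiral dioxirane) attacks the only electron-rich olefin through the spiro transition state, the L-series ketone giving the (3S) configuration at the CH carbon, so the Z geometry is stored as the cis-(2R,3S) epoxide that carries C6 and C7 of the target (about 90% ee expected, to be raised by recrystallizing a later solid such as 14), and the enoate is inert to the electrophilic oxidant.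

**Step 3**
Reactants: 4 methyl (2E)-5-[(2R,3S)-2-methyl-3-(3-oxobutyl)oxiran-2-yl]pent-2-enoate
Product: 5 methyl (2E)-5-[(2R,3S)-2-methyl-3-[3-(triethylsilyloxy)but-3-en-1-yl]oxiran-2-yl]pent-2-enoate
Conditions: lithium 2,2,6,6-tetramethylpiperidide (1.1 equiv), Et3SiCl (in situ quench), THF, −78 °C
Reagents that add atoms: chlorotriethylsilane, CC[Si](CC)(CC)Cl
Why: Kinetic enolate silylation, in which the hindered amide removes a methyl proton of the ketone faster than it can add to the enoate or open the epoxide, gives the terminal enol silane.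

**Step 4**
Reactants: 5 methyl (2E)-5-[(2R,3S)-2-methyl-3-[3-(triethylsilyloxy)but-3-en-1-yl]oxiran-2-yl]pent-2-enoate
Product: 6 methyl (2E)-5-[(1R,2S)-1-methyl-5-oxo-2-(triethylsilyloxy)cyclohexyl]pent-2-enoate
Conditions: Et3SiOTf (10 mol %), 2,6-di-tert-butyl-4-methylpyridine (15 mol %), CH2Cl2 (0.01 M), −78 °C
Reagents that add atoms: none
Why: Proposed new method: a silyl-transfer Mukaiyama-type epoxide-opening cyclization in which catalytic Et3SiOTf silylates the epoxide oxygen, the terminal enol silane attacks the tertiary oxirane carbon through a six-membered chair anti to the departing C–O bond (6-endo, borderline SN2 with inversion, so the cis-epoxide becomes the C6 quaternary centre with C5 cis to the C7 oxygen), and the silyloxocarbenium ion returns Et3Si+ to triflate to turn the catalyst over, leaving the ketone and the C7 silyl ether; the closest known reactions are epoxide-initiated cation–olefin cyclizations terminated by enol silanes, epoxy-allylsilane cyclizations and Me3SiOTf-catalysed Mukaiyama reactions with silyl transfer.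

**Step 5**
Reactants: 6 methyl (2E)-5-[(1R,2S)-1-methyl-5-oxo-2-(triethylsilyloxy)cyclohexyl]pent-2-enoate
Product: 9 methyl (1S,6R,7S)-6-methyl-1,7-bis(triethylsilyloxy)bicyclo[4.3.1]dec-2-ene-2-carboxylate, via selenide 7 (not isolated), via selenoxide 8 (not isolated)
Conditions: PhSeLi (from PhSeH, n-BuLi), THF, −78 → −30 °C; Et3SiOTf, −78 → 0 °C; then 30% H2O2, pyridine, 0 °C → rt; DBU
Reagents that add atoms: triethylsilyl trifluoromethanesulfonate, CC[Si](CC)(CC)OS(=O)(=O)C(F)(F)F
Why: Selenolate-triggered Michael–aldol cyclization (an intramolecular Morita–Baylis–Hillman surrogate) followed by selenoxide elimination: PhSe– adds to the enoate, the ester enolate closes the seven-membered ring onto the only ketone from the face of its axial tether (which fixes C1 as 1S), the aldolate is capped as its silyl ether, and oxidation–elimination restores the conjugated enoate.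

**Step 6**
Reactants: 9 methyl (1S,6R,7S)-6-methyl-1,7-bis(triethylsilyloxy)bicyclo[4.3.1]dec-2-ene-2-carboxylate; 10 (1,3-dioxolan-2-ylmethyl)magnesium bromide
Product: 12 methyl (1S,3S,6R,7S)-3-(1,3-dioxolan-2-ylmethyl)-6-methyl-1,7-bis(triethylsilyloxy)bicyclo[4.3.1]decane-2-carboxylate (both C2 epimers), via silyl ketene acetal 11 (not isolated)
Conditions: CuBr·SMe2 (20 mol %), Me3SiCl, THF, −78 → −30 °C; aq. NH4Cl
Reagents that add atoms: none
Why: Copper-catalysed conjugate addition of a Grignard reagent (Me3SiCl-accelerated), in which the face of C2=C3 turned toward the three-carbon bridge is shielded so the formylmethyl equivalent adds anti to it and sets C3, while C2 forms as a mixture on protonation and is corrected in step 7.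

**Step 7**
Reactants: 12 methyl (1S,3S,6R,7S)-3-(1,3-dioxolan-2-ylmethyl)-6-methyl-1,7-bis(triethylsilyloxy)bicyclo[4.3.1]decane-2-carboxylate
Product: 14 methyl (1S,2S,3S,6R,7S)-1,7-dihydroxy-6-methyl-3-(2-oxoethyl)bicyclo[4.3.1]decane-2-carboxylate, via C2-equilibrated acetal 13 (not isolated)
Conditions: NaOMe (0.3 equiv), MeOH, rt; then 2 M HCl, THF, rt
Reagents that add atoms: water, O
Why: Base epimerization then acid hydrolysis: methoxide equilibrates C2 to the diequatorial trans-2,3 ester (retro-aldol is blocked by the bridgehead silyl ether and β-elimination by the bridgehead itself), and aqueous acid then cleaves the dioxolane and both silyl ethers.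

**Step 8**
Reactants: 15 2-methylbut-3-en-2-ol; 16 (E)-but-2-enal
Product: 17 (2E)-4-hydroxy-4-methylpent-2-enal
Conditions: Hoveyda–Grubbs second-generation catalyst (2 mol %), 15 (3 equiv), CH2Cl2, 40 °C
Reagents that add atoms: none
Why: Olefin cross-metathesis between two partners that homodimerize slowly gives the E-enal with loss of propene.

**Step 9**
Reactants: 14 methyl (1S,2S,3S,6R,7S)-1,7-dihydroxy-6-methyl-3-(2-oxoethyl)bicyclo[4.3.1]decane-2-carboxylate; 17 (2E)-4-hydroxy-4-methylpent-2-enal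
Product: 18 methyl (1S,2S,3R,6R,7S)-1,7-dihydroxy-3-[(2E,4E)-6-hydroxy-6-methyl-1-oxohepta-2,4-dien-2-yl]-6-methylbicyclo[4.3.1]decane-2-carboxylate
Conditions: pyrrolidine (30 mol %), PhCO2H (30 mol %), 17 (3 equiv), CH2Cl2, rt
Reagents that add atoms: none
Why: Amine-catalysed crossed aldol (Mannich-type) condensation, in which the enamine of 14 adds 1,2 to the iminium ion of the non-enolizable enal 17 (1,4-attack is hindered by the quaternary γ-carbon) and amine elimination gives the thermodynamic 2E dienal with the ring carbon cis to the new vinyl CH.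

**Step 10**
Reactants: 18 methyl (1S,2S,3R,6R,7S)-1,7-dihydroxy-3-[(2E,4E)-6-hydroxy-6-methyl-1-oxohepta-2,4-dien-2-yl]-6-methylbicyclo[4.3.1]decane-2-carboxylate
Product: 19 methyl (1S,2S,3R,6R,7S)-3-[(2E,4E)-1,6-dihydroxy-6-methylhepta-2,4-dien-2-yl]-1,7-dihydroxy-6-methylbicyclo[4.3.1]decane-2-carboxylate
Conditions: NaBH4, CeCl3·7H2O, MeOH, −78 °C; pH 7 buffer at −78 °C
Reagents that add atoms: none
Why: Luche 1,2-reduction takes the cerium-activated aldehyde to the allylic alcohol without touching the diene or the methyl ester, and the cold neutral quench keeps the new primary alcohol from lactonizing onto the ester.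

**Step 11**
Reactants: 19 methyl (1S,2S,3R,6R,7S)-3-[(2E,4E)-1,6-dihydroxy-6-methylhepta-2,4-dien-2-yl]-1,7-dihydroxy-6-methylbicyclo[4.3.1]decane-2-carboxylate
Product: 20 methyl (1S,2S,3R,6R,7S)-3-[(2E,4E)-1-(acetyloxy)-6-hydroxy-6-methylhepta-2,4-dien-2-yl]-1,7-dihydroxy-6-methylbicyclo[4.3.1]decane-2-carboxylate
Conditions: Ac2O (1.1 equiv), 2,4,6-collidine, CH2Cl2, −20 → 0 °C
Reagents that add atoms: acetic anhydride, CC(=O)OC(C)=O
Why: Selective acylation, in which the primary allylic hydroxyl is acetylated far faster than the neopentyl secondary C7 hydroxyl and the two tertiary hydroxyls.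

**Compound list**
1 | nerylacetone, (5Z)-6,10-dimethylundeca-5,9-dien-2-one | CC(=O)CC/C=C(C)\CCC=C(C)C | starting material
2 | methyl acrylate | C=CC(=O)OC | starting material
3 | methyl (2E,6Z)-6-methyl-10-oxoundeca-2,6-dienoate | CC(=O)CC/C=C(C)\CC/C=C/C(=O)OC | intermediate
4 | methyl (2E)-5-[(2R,3S)-2-methyl-3-(3-oxobutyl)oxiran-2-yl]pent-2-enoate | CC(=O)CC[C@@H]1O[C@]1(C)CC/C=C/C(=O)OC | intermediate
5 | methyl (2E)-5-[(2R,3S)-2-methyl-3-[3-(triethylsilyloxy)but-3-en-1-yl]oxiran-2-yl]pent-2-enoate | C=C(O[Si](CC)(CC)CC)CC[C@@H]1O[C@]1(C)CC/C=C/C(=O)OC | intermediate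
6 | methyl (2E)-5-[(1R,2S)-1-methyl-5-oxo-2-(triethylsilyloxy)cyclohexyl]pent-2-enoate | COC(=O)/C=C/CC[C@]1(C)CC(=O)CC[C@@H]1O[Si](CC)(CC)CC | intermediate
7 | methyl (1S,6R,7S)-6-methyl-3-(phenylselanyl)-1,7-bis(triethylsilyloxy)bicyclo[4.3.1]decane-2-carboxylate (C2/C3 diastereomers; not isolated) | COC(=O)C1C([Se]c3ccccc3)CC[C@]2(C)C[C@@]1(O[Si](CC)(CC)CC)CC[C@@H]2O[Si](CC)(CC)CC | intermediate
8 | methyl (1S,6R,7S)-6-methyl-3-(phenylseleninyl)-1,7-bis(triethylsilyloxy)bicyclo[4.3.1]decane-2-carboxylate (not isolated) | COC(=O)C1C([Se](=O)c3ccccc3)CC[C@]2(C)C[C@@]1(O[Si](CC)(CC)CC)CC[C@@H]2O[Si](CC)(CC)CC | intermediate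
9 | methyl (1S,6R,7S)-6-methyl-1,7-bis(triethylsilyloxy)bicyclo[4.3.1]dec-2-ene-2-carboxylate | COC(=O)C1=CCC[C@]2(C)C[C@@]1(O[Si](CC)(CC)CC)CC[C@@H]2O[Si](CC)(CC)CC | intermediate
10 | (1,3-dioxolan-2-ylmethyl)magnesium bromide | Br[Mg]CC1OCCO1 | starting material
11 | methyl trimethylsilyl ketene acetal of ester 12, C2=C(OMe)OSiMe3 (not isolated) | COC(O[Si](C)(C)C)=C1[C@H](CC3OCCO3)CC[C@]2(C)C[C@@]1(O[Si](CC)(CC)CC)CC[C@@H]2O[Si](CC)(CC)CC | intermediate
12 | methyl (1S,3S,6R,7S)-3-(1,3-dioxolan-2-ylmethyl)-6-methyl-1,7-bis(triethylsilyloxy)bicyclo[4.3.1]decane-2-carboxylate (both C2 epimers) | COC(=O)C1[C@H](CC3OCCO3)CC[C@]2(C)C[C@@]1(O[Si](CC)(CC)CC)CC[C@@H]2O[Si](CC)(CC)CC | intermediate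
13 | methyl (1S,2S,3S,6R,7S)-3-(1,3-dioxolan-2-ylmethyl)-6-methyl-1,7-bis(triethylsilyloxy)bicyclo[4.3.1]decane-2-carboxylate (not isolated) | COC(=O)[C@H]1[C@H](CC3OCCO3)CC[C@]2(C)C[C@@]1(O[Si](CC)(CC)CC)CC[C@@H]2O[Si](CC)(CC)CC | intermediate
14 | methyl (1S,2S,3S,6R,7S)-1,7-dihydroxy-6-methyl-3-(2-oxoethyl)bicyclo[4.3.1]decane-2-carboxylate | COC(=O)[C@H]1[C@H](CC=O)CC[C@]2(C)C[C@@]1(O)CC[C@@H]2O | intermediate
15 | 2-methylbut-3-en-2-ol | CC(C)(O)C=C | starting material
16 | (E)-but-2-enal | C/C=C/C=O | starting material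
17 | (2E)-4-hydroxy-4-methylpent-2-enal | CC(C)(O)/C=C/C=O | intermediate
18 | methyl (1S,2S,3R,6R,7S)-1,7-dihydroxy-3-[(2E,4E)-6-hydroxy-6-methyl-1-oxohepta-2,4-dien-2-yl]-6-methylbicyclo[4.3.1]decane-2-carboxylate | COC(=O)[C@H]1[C@H](/C(=C\C=C\C(C)(C)O)C=O)CC[C@]2(C)C[C@@]1(O)CC[C@@H]2O | intermediate
19 | methyl (1S,2S,3R,6R,7S)-3-[(2E,4E)-1,6-dihydroxy-6-methylhepta-2,4-dien-2-yl]-1,7-dihydroxy-6-methylbicyclo[4.3.1]decane-2-carboxylate | COC(=O)[C@H]1[C@H](/C(=C\C=C\C(C)(C)O)CO)CC[C@]2(C)C[C@@]1(O)CC[C@@H]2O | intermediate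
20 | methyl (1S,2S,3R,6R,7S)-3-[(2E,4E)-1-(acetyloxy)-6-hydroxy-6-methylhepta-2,4-dien-2-yl]-1,7-dihydroxy-6-methylbicyclo[4.3.1]decane-2-carboxylate | COC(=O)[C@H]1[C@H](/C(=C\C=C\C(C)(C)O)COC(C)=O)CC[C@]2(C)C[C@@]1(O)CC[C@@H]2O | target

**Step count**
Total steps: 11. Longest linear sequence: 10 (steps 1–7 and 9–11; step 8 is the side branch).

**Steps most likely to fail, and fallbacks**

Step 4 (the proposed new cyclization) may lose out to Meinwald rearrangement of the silylated epoxide or to five-ring closure. The fallback is the established epoxy-allylsilane cyclization; it sets out from 4 and comes back at 6. Kinetic enolate triflation of 4 (lithium 2,2,6,6-tetramethylpiperidide, PhNTf2) gives the vinyl triflate F1. Pd(PPh3)4-catalysed coupling with Me3SiCH2MgCl gives the 2-substituted allylsilane F2. BF3·OEt2 at −78 °C closes ring A with the same anti opening at the tertiary oxirane carbon to give the methylidenecyclohexanol F3. Et3SiCl/imidazole gives the silyl ether F4. Ozonolysis of the electron-rich exocyclic olefin only (O3, pyridine, −78 °C, then Me2S) returns to 6.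

Step 5 (seven-membered Michael–aldol closure) may stall at the open Michael adduct, or the ester enolate may be quenched by proton transfer from the ketone. The fallback replaces the selenolate trigger by hydride; it sets out from 6 and comes back at 9. Copper hydride reductive aldol cyclization ([(Ph3P)CuH]6, toluene, −40 °C → rt) gives the saturated bridged β-hydroxy ester F5. Et3SiOTf/2,6-lutidine gives the bis-silyl ether F6. Ester enolate selenenylation (LiN(i-Pr)2, then PhSeBr, THF, −78 °C) gives the α-phenylselanyl ester F7. H2O2 oxidation with syn-elimination, which can only go toward C3, returns to 9.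

Step 9 (crossed aldol condensation) may be eroded by self-condensation of 14 or by Michael pathways. The fallback is a stepwise directed Mukaiyama aldol; it sets out from 14 and comes back at 18. Me3SiOTf/Et3N converts 14 into the tris-silylated enol ether F8. BF3·OEt2-mediated addition to the aldehyde carbon of 17 at −78 °C gives the β-hydroxy aldehyde F9. PPTS in wet THF–MeOH removes the silyl ethers and dehydrates the aldol to 18.

**Further compounds**
F1 | step 4 | methyl (2E)-5-[(2R,3S)-2-methyl-3-[3-(trifluoromethylsulfonyloxy)but-3-en-1-yl]oxiran-2-yl]pent-2-enoate | C=C(OS(=O)(=O)C(F)(F)F)CC[C@@H]1O[C@]1(C)CC/C=C/C(=O)OC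
F2 | step 4 | methyl (2E)-5-[(2R,3S)-2-methyl-3-[3-(trimethylsilylmethyl)but-3-en-1-yl]oxiran-2-yl]pent-2-enoate | C=C(C[Si](C)(C)C)CC[C@@H]1O[C@]1(C)CC/C=C/C(=O)OC
F3 | step 4 | methyl (2E)-5-[(1R,2S)-2-hydroxy-1-methyl-5-methylidenecyclohexyl]pent-2-enoate | COC(=O)/C=C/CC[C@]1(C)CC(=C)CC[C@@H]1O
F4 | step 4 | methyl (2E)-5-[(1R,2S)-1-methyl-5-methylidene-2-(triethylsilyloxy)cyclohexyl]pent-2-enoate | COC(=O)/C=C/CC[C@]1(C)CC(=C)CC[C@@H]1O[Si](CC)(CC)CC
F5 | step 5 | methyl (1S,6R,7S)-1-hydroxy-6-methyl-7-(triethylsilyloxy)bicyclo[4.3.1]decane-2-carboxylate (C2 epimers) | COC(=O)C1CCC[C@]2(C)C[C@@]1(O)CC[C@@H]2O[Si](CC)(CC)CC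
F6 | step 5 | methyl (1S,6R,7S)-6-methyl-1,7-bis(triethylsilyloxy)bicyclo[4.3.1]decane-2-carboxylate (C2 epimers) | COC(=O)C1CCC[C@]2(C)C[C@@]1(O[Si](CC)(CC)CC)CC[C@@H]2O[Si](CC)(CC)CC
F7 | step 5 | methyl (1S,6R,7S)-6-methyl-2-(phenylselanyl)-1,7-bis(triethylsilyloxy)bicyclo[4.3.1]decane-2-carboxylate (C2 epimers) | COC(=O)C1([Se]c3ccccc3)CCC[C@]2(C)C[C@@]1(O[Si](CC)(CC)CC)CC[C@@H]2O[Si](CC)(CC)CC
F8 | step 9 | methyl (1S,2S,3S,6R,7S)-6-methyl-1,7-bis(trimethylsilyloxy)-3-[2-(trimethylsilyloxy)ethenyl]bicyclo[4.3.1]decane-2-carboxylate (E/Z enol ether) | COC(=O)[C@H]1[C@H](C=CO[Si](C)(C)C)CC[C@]2(C)C[C@@]1(O[Si](C)(C)C)CC[C@@H]2O[Si](C)(C)C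
F9 | step 9 | methyl (1S,2S,3S,6R,7S)-3-[(3E)-1-formyl-2,5-dihydroxy-5-methylhex-3-en-1-yl]-6-methyl-1,7-bis(trimethylsilyloxy)bicyclo[4.3.1]decane-2-carboxylate (epimers at the two new side-chain centres) | COC(=O)[C@H]1[C@H](C(C=O)C(O)/C=C/C(C)(C)O)CC[C@]2(C)C[C@@]1(O[Si](C)(C)C)CC[C@@H]2O[Si](C)(C)C
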